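The route rests on disconnecting the C6–C7 bond (germacranolide numbering: C6 is the lactone O–CH, C7 the ring-fusion CH), the bond shared by the ten-membered carbocycle and the α-methylene-γ-butyrolactone. Because C7–C11(=C13)–C12 is a 2-carboxyallyl unit and C6 a carbinol carbon, an intramolecular chromium-mediated carbonyl allylation of an acyclic (Z)-enal (C6) bearing a 2-(bromomethyl)acrylate (C13–C11–C7) closes the ten-membered ring, sets C6 and C7, transposes the alkene to the exocyclic C11=C13 methylene and lactonizes in one operation. The precursor already carries the C1–C10 epoxide, C3–OTBS and C8–OPMB; the epoxytiglate ester is attached afterwards.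

Key step: step 14

Remark: germacranolide numbering is used throughout (C1–C10 ring, C11–C13 lactone carbons, C14 and C15 methyls). The ester side chain is read from the SMILES as (2R,3S)-2,3-dimethyloxirane-2-carboxylate (cis-dimethyl, an epoxytiglate). TES = triethylsilyl, TBS = tert-butyldimethylsilyl, PMB = 4-methoxybenzyl.

Step 1
Reactants: 1 (S)-glycidol
Product: 2 (R)-triethyl(oxiran-2-ylmethoxy)silane
Conditions: Et3SiCl, imidazole, CH2Cl2, 0 °C
Reagents that add atoms: chlorotriethylsilane CC[Si](Cl)(CC)CC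
Why: O-silylation of the primary alcohol leaves the stereocenter untouched (the descriptor changes from S to R by priority only).

Step 2
Reactants: 2 (R)-triethyl(oxiran-2-ylmethoxy)silane
Product: 3 (R)-1-(triethylsilyloxy)pent-4-yn-2-ol
Conditions: LiC≡CH·H2NCH2CH2NH2, DMSO, 0 °C → rt
Reagents that add atoms: lithium acetylide–ethylenediamine complex [Li+].[C-]#C.NCCN
Why: SN2 opening of the terminal epoxide at its CH2 carbon by acetylide carries the glycidol stereocenter unchanged into the C8 carbinol.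

Step 3
Reactants: 3 (R)-1-(triethylsilyloxy)pent-4-yn-2-ol
Product: 4 (R)-triethyl{[2-(4-methoxybenzyloxy)pent-4-yn-1-yl]oxy}silane
Conditions: 2-(4-methoxybenzyloxy)-4-methylquinoline, MeOTf, MgO, PhCF3, 0 °C → rt
Reagents that add atoms: 2-(4-methoxybenzyloxy)-4-methylquinoline COc1ccc(COc2cc(C)c3ccccc3n2)cc1
Why: neutral p-methoxybenzyl transfer from the N-methylated quinolinium ether (benzylic etherification without acid or base) protects the secondary alcohol, so the neighbouring primary silyl ether should neither cleave nor migrate.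

Step 4
Reactants: 4 (R)-triethyl{[2-(4-methoxybenzyloxy)pent-4-yn-1-yl]oxy}silane
Product: 7 (3E,6R)-6-(4-methoxybenzyloxy)-4-methyl-7-(triethylsilyloxy)hept-3-en-1-ol, via alkenylalane 5 (not isolated), via lithium alkenylalanate 6 (not isolated)
Conditions: Me3Al, Cp2ZrCl2 (cat.), CH2Cl2, 0 °C → rt; then n-BuLi, hexane/THF, −78 °C; ethylene oxide, −78 °C → rt
Reagents that add atoms: trimethylaluminium C[Al](C)C; ethylene oxide C1CO1
Why: zirconium-catalysed syn methylalumination of the terminal alkyne (Negishi carboalumination) fixes the E trisubstituted C1=C10 alkene, and the ate complex opens ethylene oxide with retention of that geometry.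

Step 5
Reactants: 7 (3E,6R)-6-(4-methoxybenzyloxy)-4-methyl-7-(triethylsilyloxy)hept-3-en-1-ol
Product: 8 (3E,6R)-6-(4-methoxybenzyloxy)-4-methyl-7-(triethylsilyloxy)hept-3-enal
Conditions: Dess–Martin periodinane, NaHCO3, CH2Cl2, 0 °C
Reagents that add atoms: none
Why: buffered hypervalent-iodine oxidation should give the β,γ-unsaturated aldehyde without moving the alkene into conjugation; it is used crude.

Step 6
Reactants: 9 but-2-yn-1-ol
Product: 11 (Z)-3-iodobut-2-en-1-ol, via cyclic alkenylaluminate 10 (not isolated)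
Conditions: NaAlH2(OCH2CH2OMe)2, THF, 0 °C → rt; then I2, −78 °C
Reagents that add atoms: iodine II
Why: hydroxyl-directed anti hydroalumination of the propargylic alcohol puts aluminium on C3, and iodinolysis with retention gives the (Z)-vinyl iodide.

Step 7
Reactants: 11 (Z)-3-iodobut-2-en-1-ol
Product: 12 (Z)-triethyl[(3-iodobut-2-en-1-yl)oxy]silane
Conditions: Et3SiCl, imidazole, CH2Cl2, 0 °C
Reagents that add atoms: chlorotriethylsilane CC[Si](Cl)(CC)CC
Why: O-silylation of the primary allylic alcohol, alkene geometry untouched.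

Step 8
Reactants: 8 (3E,6R)-6-(4-methoxybenzyloxy)-4-methyl-7-(triethylsilyloxy)hept-3-enal; 12 (Z)-triethyl[(3-iodobut-2-en-1-yl)oxy]silane
Product: 14 (2Z,4S,6E,9R)-9-(4-methoxybenzyloxy)-3,7-dimethyl-1,10-bis(triethylsilyloxy)deca-2,6-dien-4-ol, via alkenylchromium dichloride 13 (not isolated)
Conditions: CrCl2, NiCl2 (cat.), chiral oxazoline–sulfonamide ligand (enantiomer directing Re-face addition), Et3N, THF, rt
Reagents that add atoms: none
Why: asymmetric Nozaki–Hiyama–Kishi alkenylation, in which the alkenylchromium formed with retention of the Z geometry adds to the aldehyde and the chiral ligand on chromium sets C3 (C4 of the chain) as S by Re-face attack, the remote C8 center exerting no control.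

Step 9
Reactants: 14 (2Z,4S,6E,9R)-9-(4-methoxybenzyloxy)-3,7-dimethyl-1,10-bis(triethylsilyloxy)deca-2,6-dien-4-ol
Product: 15 (2Z,4S,6E,9R)-4-(tert-butyldimethylsilyloxy)-9-(4-methoxybenzyloxy)-3,7-dimethyl-1,10-bis(triethylsilyloxy)deca-2,6-diene
Conditions: TBSOTf, 2,6-lutidine, CH2Cl2, −78 °C
Reagents that add atoms: tert-butyldimethylsilyl trifluoromethanesulfonate CC(C)(C)[Si](C)(C)OS(=O)(=O)C(F)(F)F
Why: silylation of the secondary allylic alcohol with the reactive triflate under non-nucleophilic base leaves the primary TES ethers in place.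

Step 10
Reactants: 15 (2Z,4S,6E,9R)-4-(tert-butyldimethylsilyloxy)-9-(4-methoxybenzyloxy)-3,7-dimethyl-1,10-bis(triethylsilyloxy)deca-2,6-diene
Product: 16 (2Z,4S,6R,7R,9R)-4-(tert-butyldimethylsilyloxy)-6,7-epoxy-9-(4-methoxybenzyloxy)-3,7-dimethyl-1,10-bis(triethylsilyloxy)dec-2-ene
Conditions: D-fructose-derived ketone catalyst (1,2:4,5-di-O-isopropylidene-β-D-erythro-2,3-hexodiulo-2,6-pyranose), KHSO5 (as 2KHSO5·KHSO4·K2SO4), K2CO3, Bu4NHSO4, MeCN/CH2(OMe)2/aq. buffer pH 10.5, 0 °C
Reagents that add atoms: potassium peroxymonosulfate [K+].[O-]S(=O)(=O)OO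
Why: Shi epoxidation, in which the chiral dioxirane attacks the electron-rich E trisubstituted C1=C10 alkene through a spiro transition state on the face that gives the (1R,10R) epoxide (reagent control), while the C4=C5 alkene is deactivated by its two allylic oxygens.

Step 11
Reactants: 16 (2Z,4S,6R,7R,9R)-4-(tert-butyldimethylsilyloxy)-6,7-epoxy-9-(4-methoxybenzyloxy)-3,7-dimethyl-1,10-bis(triethylsilyloxy)dec-2-ene
Product: 17 (2Z,4S,6R,7R,9R)-4-(tert-butyldimethylsilyloxy)-6,7-epoxy-9-(4-methoxybenzyloxy)-3,7-dimethyldec-2-enedial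
Conditions: (COCl)2, DMSO, CH2Cl2, −78 → −40 °C; then Et3N, −78 → 0 °C
Reagents that add atoms: none
Why: Swern conditions convert primary TES ethers directly into aldehydes (silyl transfer to the activated sulfoxide, then ylide fragmentation), so both chain ends should be oxidized at once while the secondary TBS ether, the PMB ether and the epoxide remain.

Step 12
Reactants: 17 (2Z,4S,6R,7R,9R)-4-(tert-butyldimethylsilyloxy)-6,7-epoxy-9-(4-methoxybenzyloxy)-3,7-dimethyldec-2-enedial
Product: 18 methyl (4R,6R,7R,9S,10Z)-9-(tert-butyldimethylsilyloxy)-6,7-epoxy-3-hydroxy-4-(4-methoxybenzyloxy)-6,10-dimethyl-2-methylidene-12-oxododec-10-enoate (both C3 epimers)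
Conditions: methyl acrylate (excess), DABCO, MeOH, rt
Reagents that add atoms: methyl acrylate C=CC(=O)OC
Why: the Morita–Baylis–Hillman reaction should occur chemoselectively at the unhindered, inductively activated α-alkoxy aldehyde (C7) and not at the β,β-disubstituted enal; the new carbinol forms as an epimer mixture that the next step erases.

Step 13
Reactants: 18 methyl (4R,6R,7R,9S,10Z)-9-(tert-butyldimethylsilyloxy)-6,7-epoxy-3-hydroxy-4-(4-methoxybenzyloxy)-6,10-dimethyl-2-methylidene-12-oxododec-10-enoate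
Product: 19 methyl (2Z,4R,6R,7R,9S,10Z)-2-(bromomethyl)-9-(tert-butyldimethylsilyloxy)-6,7-epoxy-4-(4-methoxybenzyloxy)-6,10-dimethyl-12-oxododeca-2,10-dienoate
Conditions: NBS, Me2S, CH2Cl2, 0 °C
Reagents that add atoms: N-bromosuccinimide O=C1CCC(=O)N1Br
Why: the bromosulfonium reagent activates the allylic alcohol and bromide returns in SN2′ fashion at the terminal CH2, giving the conjugated (Z)-2-(bromomethyl)enoate (C8 anti to the ester) without acid strong enough to open the epoxide.

Step 14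
Reactants: 19 methyl (2Z,4R,6R,7R,9S,10Z)-2-(bromomethyl)-9-(tert-butyldimethylsilyloxy)-6,7-epoxy-4-(4-methoxybenzyloxy)-6,10-dimethyl-12-oxododeca-2,10-dienoate
Product: 22 (1R,3S,6R,7R,8R,10R,4Z)-3-(tert-butyldimethylsilyloxy)-1,10-epoxy-8-(4-methoxybenzyloxy)germacra-4,11(13)-dien-12,6-olide, via allylchromium dichloride 20 (not isolated), via ring-closed hydroxy ester 21 (not isolated)
Conditions: CrCl2 (excess), THF, rt, slow addition at high dilution (about 0.003 M); aqueous work-up
Reagents that add atoms: none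
Why: Two equivalents of CrCl2 reduce the allylic C–Br bond to a σ-allyl complex of trivalent chromium, which adds through its γ-carbon C7 to the C6 aldehyde in a six-membered Zimmerman–Traxler chair with allylic transposition (creating the C11=C13 methylene), after which the chromium alkoxide acylates itself on the methyl ester; the closest known reaction type is the intramolecular Nozaki–Hiyama–Kishi-type 2-(alkoxycarbonyl)allylation used to close medium and large carbocycles. The ten-membered ring closes in a 10-exo-trig mode (C7 onto the C6 carbonyl) and the lactone in a 5-exo-trig mode (O6 onto C12). C6 and C7 are set together: after σ–π–σ equilibration of the allyl fragment, the chair that carries both ends of the tether (C5 on the aldehyde, C8 on the allyl terminus) pseudo-equatorial gives the 6,7-anti adduct and hence the trans-fused lactone. The sense at C7 is controlled by C8: allylic 1,3-strain holds C8–H in the allyl plane, the PMB ether points outward, and C6 bonds to the face anti to C9, the arrangement in which the six-atom tether spans without eclipsing, which should give 7R and with it 6R. The step needs γ- over α-attack (α would give a twelve-membered ring), 1,2- over 1,4-addition and ring closure over oligomerization, which the closed chromium transition state and slow addition at high dilution are meant to secure. The epoxide, the silyl ether and the Z-enal are expected to survive these neutral, non-basic conditions.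

Step 15
Reactants: 22 (1R,3S,6R,7R,8R,10R,4Z)-3-(tert-butyldimethylsilyloxy)-1,10-epoxy-8-(4-methoxybenzyloxy)germacra-4,11(13)-dien-12,6-olide
Product: 23 (1R,3S,6R,7R,8R,10R,4Z)-3-(tert-butyldimethylsilyloxy)-1,10-epoxy-8-hydroxygermacra-4,11(13)-dien-12,6-olide
Conditions: DDQ, CH2Cl2/pH 7 buffer, 0 °C
Reagents that add atoms: none
Why: oxidative cleavage of the p-methoxybenzyl ether through its benzylic cation and hemiacetal frees the C8 hydroxyl, the TBS ether, the epoxide and the alkenes being inert.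

Step 16
Reactants: 24 (E)-2-methylbut-2-en-1-ol
Product: 25 [(2S,3S)-2,3-dimethyloxiran-2-yl]methanol
Conditions: Ti(OiPr)4, L-(+)-diethyl tartrate, t-BuOOH, 4 Å molecular sieves, CH2Cl2, −20 °C
Reagents that add atoms: tert-butyl hydroperoxide CC(C)(C)OO
Why: Sharpless asymmetric epoxidation, in which the L-(+)-tartrate complex delivers oxygen to the face that gives the (2S,3S) epoxy alcohol, the cis relation of the two methyl groups following from the E alkene.

Step 17
Reactants: 25 [(2S,3S)-2,3-dimethyloxiran-2-yl]methanol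
Product: 26 (2R,3S)-2,3-dimethyloxirane-2-carboxylic acid
Conditions: RuCl3 (cat.), NaIO4, MeCN/EtOAc/H2O, rt
Reagents that add atoms: sodium periodate [Na+].[O-]I(=O)(=O)=O; water O
Why: RuO4-type oxidation of the primary alcohol to the acid (via the aldehyde hydrate) leaves both epoxide stereocenters untouched, the change from 2S to 2R being a priority change only.

Step 18
Reactants: 23 (1R,3S,6R,7R,8R,10R,4Z)-3-(tert-butyldimethylsilyloxy)-1,10-epoxy-8-hydroxygermacra-4,11(13)-dien-12,6-olide; 26 (2R,3S)-2,3-dimethyloxirane-2-carboxylic acid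
Product: 28 (1R,3S,6R,7R,8R,10R,4Z)-3-(tert-butyldimethylsilyloxy)-8-[(2R,3S)-2,3-dimethyloxirane-2-carbonyloxy]-1,10-epoxygermacra-4,11(13)-dien-12,6-olide, via mixed anhydride 27 (not isolated)
Conditions: 2,4,6-trichlorobenzoyl chloride, Et3N, THF, rt; then 23, DMAP, toluene, rt
Reagents that add atoms: none
Why: Yamaguchi esterification through the mixed anhydride and its acylpyridinium should acylate the hindered C8 alcohol with retention at every center.

Step 19
Reactants: 28 (1R,3S,6R,7R,8R,10R,4Z)-3-(tert-butyldimethylsilyloxy)-8-[(2R,3S)-2,3-dimethyloxirane-2-carbonyloxy]-1,10-epoxygermacra-4,11(13)-dien-12,6-olide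
Product: 29 (1R,3S,6R,7R,8R,10R,4Z)-8-[(2R,3S)-2,3-dimethyloxirane-2-carbonyloxy]-1,10-epoxy-3-hydroxygermacra-4,11(13)-dien-12,6-olide (CNP0268255.6)
Conditions: HF·pyridine, pyridine, THF, 0 °C → rt
Reagents that add atoms: none
Why: buffered fluoride desilylation should remove the allylic TBS ether without opening either epoxide or adding to the α-methylene lactone.

Compound list

1 | (S)-glycidol | OC[C@H]1CO1 | starting material
2 | (R)-triethyl(oxiran-2-ylmethoxy)silane | CC[Si](CC)(CC)OC[C@H]1CO1 | intermediate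
3 | (R)-1-(triethylsilyloxy)pent-4-yn-2-ol | C#CC[C@@H](O)CO[Si](CC)(CC)CC | intermediate
4 | (R)-triethyl{[2-(4-methoxybenzyloxy)pent-4-yn-1-yl]oxy}silane | C#CC[C@@H](OCc1ccc(OC)cc1)CO[Si](CC)(CC)CC | intermediate
5 | (E)-dimethyl[(4R)-4-(4-methoxybenzyloxy)-2-methyl-5-(triethylsilyloxy)pent-1-en-1-yl]alane | C[Al](C)/C=C(\C)C[C@@H](OCc1ccc(OC)cc1)CO[Si](CC)(CC)CC | intermediate (not isolated)
6 | lithium butyl(dimethyl)alanate of 5 | [Li+].CCCC[Al-](C)(C)/C=C(\C)C[C@@H](OCc1ccc(OC)cc1)CO[Si](CC)(CC)CC | intermediate (not isolated)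
7 | (3E,6R)-6-(4-methoxybenzyloxy)-4-methyl-7-(triethylsilyloxy)hept-3-en-1-ol | OCC/C=C(\C)C[C@@H](OCc1ccc(OC)cc1)CO[Si](CC)(CC)CC | intermediate
8 | (3E,6R)-6-(4-methoxybenzyloxy)-4-methyl-7-(triethylsilyloxy)hept-3-enal | O=CC/C=C(\C)C[C@@H](OCc1ccc(OC)cc1)CO[Si](CC)(CC)CC | intermediate
9 | but-2-yn-1-ol | CC#CCO | starting material
10 | sodium 2,2-bis(2-methoxyethoxy)-3-methyl-2,5-dihydro-1,2-oxaaluminol-2-uide (cyclic alkenylaluminate) | [Na+].CC1=CCO[Al-]1(OCCOC)OCCOC | intermediate (not isolated)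
11 | (Z)-3-iodobut-2-en-1-ol | OC/C=C(/C)I | intermediate
12 | (Z)-triethyl[(3-iodobut-2-en-1-yl)oxy]silane | CC[Si](CC)(CC)OC/C=C(/C)I | intermediate
13 | (Z)-[4-(triethylsilyloxy)but-2-en-2-yl]chromium dichloride | CC[Si](CC)(CC)OC/C=C(/C)[Cr](Cl)Cl | intermediate (not isolated)
14 | (2Z,4S,6E,9R)-9-(4-methoxybenzyloxy)-3,7-dimethyl-1,10-bis(triethylsilyloxy)deca-2,6-dien-4-ol | CC[Si](CC)(CC)OC/C=C(/C)[C@@H](O)C/C=C(\C)C[C@@H](OCc1ccc(OC)cc1)CO[Si](CC)(CC)CC | intermediate
15 | (2Z,4S,6E,9R)-4-(tert-butyldimethylsilyloxy)-9-(4-methoxybenzyloxy)-3,7-dimethyl-1,10-bis(triethylsilyloxy)deca-2,6-diene | CC[Si](CC)(CC)OC/C=C(/C)[C@@H](O[Si](C)(C)C(C)(C)C)C/C=C(\C)C[C@@H](OCc1ccc(OC)cc1)CO[Si](CC)(CC)CC | intermediate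
16 | (2Z,4S,6R,7R,9R)-4-(tert-butyldimethylsilyloxy)-6,7-epoxy-9-(4-methoxybenzyloxy)-3,7-dimethyl-1,10-bis(triethylsilyloxy)dec-2-ene | CC[Si](CC)(CC)OC/C=C(/C)[C@@H](O[Si](C)(C)C(C)(C)C)C[C@H]1O[C@]1(C)C[C@@H](OCc1ccc(OC)cc1)CO[Si](CC)(CC)CC | intermediate
17 | (2Z,4S,6R,7R,9R)-4-(tert-butyldimethylsilyloxy)-6,7-epoxy-9-(4-methoxybenzyloxy)-3,7-dimethyldec-2-enedial | O=C/C=C(/C)[C@@H](O[Si](C)(C)C(C)(C)C)C[C@H]1O[C@]1(C)C[C@@H](OCc1ccc(OC)cc1)C=O | intermediate
18 | methyl (4R,6R,7R,9S,10Z)-9-(tert-butyldimethylsilyloxy)-6,7-epoxy-3-hydroxy-4-(4-methoxybenzyloxy)-6,10-dimethyl-2-methylidene-12-oxododec-10-enoate (both C3 epimers) | O=C/C=C(/C)[C@@H](O[Si](C)(C)C(C)(C)C)C[C@H]1O[C@]1(C)C[C@@H](OCc1ccc(OC)cc1)C(O)C(=C)C(=O)OC | intermediate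
19 | methyl (2Z,4R,6R,7R,9S,10Z)-2-(bromomethyl)-9-(tert-butyldimethylsilyloxy)-6,7-epoxy-4-(4-methoxybenzyloxy)-6,10-dimethyl-12-oxododeca-2,10-dienoate | O=C/C=C(/C)[C@@H](O[Si](C)(C)C(C)(C)C)C[C@H]1O[C@]1(C)C[C@@H](OCc1ccc(OC)cc1)/C=C(\CBr)C(=O)OC | intermediate
20 | allylchromium dichloride from 19 (chromium on C13; C7=C11 geometry equilibrating) | O=C/C=C(/C)[C@@H](O[Si](C)(C)C(C)(C)C)C[C@H]1O[C@]1(C)C[C@@H](OCc1ccc(OC)cc1)C=C(C[Cr](Cl)Cl)C(=O)OC | intermediate (not isolated)
21 | methyl (1R,3S,6R,7S,8R,10R,4Z)-3-(tert-butyldimethylsilyloxy)-1,10-epoxy-6-hydroxy-8-(4-methoxybenzyloxy)germacra-4,11(13)-dien-12-oate (formed as its chromium alkoxide; 7S here is the same spatial arrangement as 7R in 22) | O[C@@H]1/C=C(/C)[C@@H](O[Si](C)(C)C(C)(C)C)C[C@H]2O[C@]2(C)C[C@@H](OCc2ccc(OC)cc2)[C@H]1C(=C)C(=O)OC | intermediate (not isolated)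
22 | (1R,3S,6R,7R,8R,10R,4Z)-3-(tert-butyldimethylsilyloxy)-1,10-epoxy-8-(4-methoxybenzyloxy)germacra-4,11(13)-dien-12,6-olide | C=C1C(=O)O[C@@H]2/C=C(/C)[C@@H](O[Si](C)(C)C(C)(C)C)C[C@H]3O[C@]3(C)C[C@@H](OCc3ccc(OC)cc3)[C@@H]12 | intermediate
23 | (1R,3S,6R,7R,8R,10R,4Z)-3-(tert-butyldimethylsilyloxy)-1,10-epoxy-8-hydroxygermacra-4,11(13)-dien-12,6-olide | C=C1C(=O)O[C@@H]2/C=C(/C)[C@@H](O[Si](C)(C)C(C)(C)C)C[C@H]3O[C@]3(C)C[C@@H](O)[C@@H]12 | intermediate
24 | (E)-2-methylbut-2-en-1-ol | C/C=C(\C)CO | starting material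
25 | [(2S,3S)-2,3-dimethyloxiran-2-yl]methanol | OC[C@]1(C)O[C@H]1C | intermediate
26 | (2R,3S)-2,3-dimethyloxirane-2-carboxylic acid | OC(=O)[C@]1(C)O[C@H]1C | intermediate
27 | (2R,3S)-2,3-dimethyloxirane-2-carboxylic 2,4,6-trichlorobenzoic anhydride | O=C(OC(=O)c1c(Cl)cc(Cl)cc1Cl)[C@]2(C)O[C@H]2C | intermediate (not isolated)
28 | (1R,3S,6R,7R,8R,10R,4Z)-3-(tert-butyldimethylsilyloxy)-8-[(2R,3S)-2,3-dimethyloxirane-2-carbonyloxy]-1,10-epoxygermacra-4,11(13)-dien-12,6-olide | C=C1C(=O)O[C@@H]2/C=C(/C)[C@@H](O[Si](C)(C)C(C)(C)C)C[C@H]3O[C@]3(C)C[C@@H](OC(=O)[C@]3(C)O[C@H]3C)[C@@H]12 | intermediate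
29 | (1R,3S,6R,7R,8R,10R,4Z)-8-[(2R,3S)-2,3-dimethyloxirane-2-carbonyloxy]-1,10-epoxy-3-hydroxygermacra-4,11(13)-dien-12,6-olide (CNP0268255.6) | C=C1C(=O)O[C@@H]2/C=C(/C)[C@@H](O)C[C@H]3O[C@]3(C)C[C@@H](OC(=O)[C@]3(C)O[C@H]3C)[C@@H]12 | target

Total step count: 19. Longest linear sequence: 15 steps (steps 1–5, 8–15, 18 and 19).

Steps most likely to fail

1. Step 14 (key ring closure). The closure may run through the chair with C8 axial (syn mode, giving the cis-fused lactone), may take the wrong face of C7, or may lose material to oligomerization. Fallback from 19 back to 22, for the case that the syn mode dominates: the chromium closure is accepted as a route to the cis-fused (1R,3S,6S,7R,8R,10R,4Z)-3-(tert-butyldimethylsilyloxy)-1,10-epoxy-8-(4-methoxybenzyloxy)germacra-4,11(13)-dien-12,6-olide F1. This lactone is opened with LiOH (THF/H2O, 0 °C, careful acidification to pH 5) to (1R,3S,6S,7S,8R,10R,4Z)-3-(tert-butyldimethylsilyloxy)-1,10-epoxy-6-hydroxy-8-(4-methoxybenzyloxy)germacra-4,11(13)-dien-12-oic acid F2. An invertive Mitsunobu lactonization (PPh3, diisopropyl azodicarboxylate, THF, 0 °C) then lets the carboxylate displace the activated allylic C6 oxygen with inversion, which should return the trans-fused lactone 22. The stereochemical approach changes from direct anti closure to syn closure followed by SN2 relactonization.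

2. Step 12 (Morita–Baylis–Hillman reaction on the dialdehyde). The slow amine-catalysed process may allow loss of the Z geometry of the enal or epimerization at C8 next to the reacting aldehyde. Fallback from 17 to 18 without new compounds: the acrylate unit is delivered as a preformed nucleophile instead of by amine catalysis. [α-(Methoxycarbonyl)vinyl]diisobutylalane, made from methyl propiolate and i-Bu2AlH with N-methylmorpholine N-oxide (THF, 0 °C), is added to 17 at −78 °C (vinylalumination). The more electrophilic α-alkoxy aldehyde is expected to react first, giving 18 under non-basic conditions.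

3. Step 8 (asymmetric alkenylation). Face selection at the new carbinol may be insufficient, or the Z geometry may partly scramble on chromium. Fallback from 8 and 12 back to 14: the coupling is run without chiral ligand (CrCl2, NiCl2 cat., DMSO/THF) to give the epimer mixture (2Z,4RS,6E,9R)-9-(4-methoxybenzyloxy)-3,7-dimethyl-1,10-bis(triethylsilyloxy)deca-2,6-dien-4-ol F3. Dess–Martin oxidation gives (2Z,6E,9R)-9-(4-methoxybenzyloxy)-3,7-dimethyl-1,10-bis(triethylsilyloxy)deca-2,6-dien-4-one F4. Corey–Bakshi–Shibata reduction with the (R)-methyl-oxazaborolidine and catecholborane (toluene, −78 °C) then sets the 4S carbinol by reagent control and returns 14.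

Further compounds

F1 | step 14 | (1R,3S,6S,7R,8R,10R,4Z)-3-(tert-butyldimethylsilyloxy)-1,10-epoxy-8-(4-methoxybenzyloxy)germacra-4,11(13)-dien-12,6-olide (6-epimer of 22) | C=C1C(=O)O[C@H]2/C=C(/C)[C@@H](O[Si](C)(C)C(C)(C)C)C[C@H]3O[C@]3(C)C[C@@H](OCc3ccc(OC)cc3)[C@@H]12
F2 | step 14 | (1R,3S,6S,7S,8R,10R,4Z)-3-(tert-butyldimethylsilyloxy)-1,10-epoxy-6-hydroxy-8-(4-methoxybenzyloxy)germacra-4,11(13)-dien-12-oic acid | O[C@H]1/C=C(/C)[C@@H](O[Si](C)(C)C(C)(C)C)C[C@H]2O[C@]2(C)C[C@@H](OCc2ccc(OC)cc2)[C@H]1C(=C)C(=O)O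
F0 | step 12 | none | none
F3 | step 8 | (2Z,4RS,6E,9R)-9-(4-methoxybenzyloxy)-3,7-dimethyl-1,10-bis(triethylsilyloxy)deca-2,6-dien-4-ol | CC[Si](CC)(CC)OC/C=C(/C)C(O)C/C=C(\C)C[C@@H](OCc1ccc(OC)cc1)CO[Si](CC)(CC)CC
F4 | step 8 | (2Z,6E,9R)-9-(4-methoxybenzyloxy)-3,7-dimethyl-1,10-bis(triethylsilyloxy)deca-2,6-dien-4-one | CC[Si](CC)(CC)OC/C=C(/C)C(=O)C/C=C(\C)C[C@@H](OCc1ccc(OC)cc1)CO[Si](CC)(CC)CC
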